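The route rests on cutting the aryl ether bond O1–C7a of the dihydrofuran ring. This unfolds the trans C2/C3 pair into an open-chain syn aldol pair, built from a ring B arylacetyl imide and silyl-protected syringaldehyde (ring A). In one operation the key step joins the free C2 hydroxyl to C7a under palladium catalysis. It closes the five-membered ring and leaves both stereocentres untouched, so syn becomes trans. It exploits that C7a, the old vanillin phenol carbon, can carry a triflate and lies para to the C5 formyl group, which renders ring B electron-poor. The precursor is ArA–CH(OH)–CH(ArB)–CH2OSiR3 with OTf at C7a, OMe at C7 and CHO at C5.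

Key step: step 13

Remark on numbering and configuration: benzofuran numbering is used (O1, C2, C3, C3a, C4–C7, C7a; C9 is the CH2OH carbon on C3). The target SMILES reads as (2R,3S), trans, with an E alkene. The (R)-auxiliary gives the (2R,3R) syn adduct, which becomes the (1R,2S) diol and then the (2R,3S) ring.

Design notes:
- **Ring A phenol.** It is carried as a triisopropylsilyl ether. One buffered fluoride treatment then frees it together with the C9 hydroxyl, so the acid-labile cinnamyl alcohol and the C2 benzylic aryl ether never meet acid.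
- **C5 formyl group.** It is masked as a 1,3-dioxolane. On the electron-poor ring B this acetal is inert enough for the chlorite oxidation and for Bu2BOTf. It should still hydrolyse far faster than the C2 carbinol ionises.
- **C9 oxygen.** tert-Butyldiphenylsilyl is chosen because it is among the silyl groups least prone to O-to-O migration under carbonate.

Step 1
Reactants: 1 vanillin
Product: 2 4-(allyloxy)-3-methoxybenzaldehyde
Conditions: allyl bromide, K2CO3, acetone, reflux
Reagents that add atoms: allyl bromide, C=CCBr
Why: Williamson ether synthesis: carbonate deprotonates the acidic para-formyl phenol and the phenoxide displaces bromide from the allylic halide at oxygen.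

Step 2
Reactants: 2 4-(allyloxy)-3-methoxybenzaldehyde
Product: 4 3-allyl-4-hydroxy-5-methoxybenzaldehyde (5-allylvanillin), via ortho-allyl cyclohexadienone 3 (not isolated)
Conditions: PhNEt2, 200 °C, N2
Reagents that add atoms: none
Why: Aromatic Claisen rearrangement: the [3,3]-sigmatropic shift delivers the allyl group to the only unsubstituted ortho carbon (the future C3a) and enolisation of dienone 3 restores the aromatic phenol.

Step 3
Reactants: 4 5-allylvanillin
Product: 5 2-allyl-4-formyl-6-methoxyphenyl trifluoromethanesulfonate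
Conditions: Tf2O, pyridine, CH2Cl2, 0 °C
Reagents that add atoms: trifluoromethanesulfonic anhydride, O=S(=O)(OS(=O)(=O)C(F)(F)F)C(F)(F)F
Why: O-Sulfonylation of a phenol: pyridine-activated Tf2O converts the acidic phenol into the aryl triflate that later serves as the leaving group on C7a and meanwhile deactivates ring B towards the oxidants to come.

Step 4
Reactants: 5 aryl triflate aldehyde
Product: 6 2-allyl-4-(1,3-dioxolan-2-yl)-6-methoxyphenyl trifluoromethanesulfonate
Conditions: HOCH2CH2OH, p-TsOH·H2O (cat.), toluene, reflux, Dean–Stark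
Reagents that add atoms: ethylene glycol, OCCO
Why: Acid-catalysed acetalisation with azeotropic removal of water: the electron-poor aldehyde acetalises readily, and the triflate and the allyl group are inert to catalytic sulfonic acid.

Step 5
Reactants: 6 allyl dioxolane triflate
Product: 8 4-(1,3-dioxolan-2-yl)-2-methoxy-6-(2-oxoethyl)phenyl trifluoromethanesulfonate, via vicinal diol 7 (not isolated)
Conditions: OsO4 (cat.), NaIO4, 2,6-lutidine, dioxane–H2O, rt; crude product taken on at once
Reagents that add atoms: osmium tetroxide, O=[Os](=O)(=O)=O; sodium periodate, [Na+].[O-]I(=O)(=O)=O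
Why: Lemieux–Johnson oxidative cleavage: catalytic OsO4 dihydroxylates the only alkene, periodate cleaves diol 7 in situ, and 2,6-lutidine keeps the medium near neutral so that the acetal and the enolisable aldehyde survive.

Step 6
Reactants: 8 arylacetaldehyde
Product: 9 2-[5-(1,3-dioxolan-2-yl)-3-methoxy-2-(trifluoromethylsulfonyloxy)phenyl]acetic acid
Conditions: NaClO2, NaH2PO4, 2-methyl-2-butene, t-BuOH–H2O, 0 °C → rt; citric acid work-up
Reagents that add atoms: sodium chlorite, [Na+].[O-]Cl=O
Why: Pinnick oxidation: chlorous acid oxidises the aliphatic aldehyde, the masked aromatic aldehyde cannot react, and 2-methyl-2-butene traps the hypochlorous acid before it can chlorinate ring B.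

Step 7
Reactants: 9 arylacetic acid; 10 (R)-4-benzyl-2-oxazolidinone
Product: 12 (R)-4-benzyl-3-{2-[5-(1,3-dioxolan-2-yl)-3-methoxy-2-(trifluoromethylsulfonyloxy)phenyl]acetyl}oxazolidin-2-one, via mixed pivalic anhydride 11 (not isolated)
Conditions: PivCl, Et3N, THF, −20 °C; then LiCl, 10, −20 °C → rt
Reagents that add atoms: none
Why: N-Acylation of an oxazolidinone through a mixed anhydride: the LiCl/Et3N variant acylates the auxiliary at the unhindered arylacetyl carbonyl of 11 without strong base, which avoids ketene formation from the acidic arylacetyl unit.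

Step 8
Reactants: 13 syringaldehyde
Product: 14 3,5-dimethoxy-4-(triisopropylsilyloxy)benzaldehyde
Conditions: i-Pr3SiCl, imidazole, DMF, rt
Reagents that add atoms: chlorotriisopropylsilane, CC(C)[Si](Cl)(C(C)C)C(C)C
Why: Silyl ether formation: imidazole-promoted silylation caps the acidic phenol with a bulky group shielded by two flanking methoxy groups, so it should resist borohydride, carbonate and phosphonate anion yet fall to fluoride.

Step 9
Reactants: 12 arylacetyl imide; 14 silyl-protected syringaldehyde
Product: 17 (R)-4-benzyl-3-{(2R,3R)-3-[3,5-dimethoxy-4-(triisopropylsilyloxy)phenyl]-2-[5-(1,3-dioxolan-2-yl)-3-methoxy-2-(trifluoromethylsulfonyloxy)phenyl]-3-hydroxypropanoyl}oxazolidin-2-one (syn), via Z boron enolate 15 (not isolated), via boron aldolate 16 (not isolated)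
Conditions: Bu2BOTf, Et3N, CH2Cl2, −78 → 0 °C; 14, −78 → 0 °C; then pH 7 buffer (KH2PO4/K2HPO4), MeOH, H2O2, 0 °C
Reagents that add atoms: none
Why: Evans boron syn aldol: soft enolisation gives the Z enolate, which reacts through a closed Zimmerman–Traxler chair with the imide dipoles opposed and on the face away from the benzyl group of the (R)-auxiliary, which should set both new centres (future C3 and C2) as the (2R,3R) syn pair.

Step 10
Reactants: 17 syn aldol adduct
Product: 18 2-{(1R,2S)-1-[3,5-dimethoxy-4-(triisopropylsilyloxy)phenyl]-1,3-dihydroxypropan-2-yl}-4-(1,3-dioxolan-2-yl)-6-methoxyphenyl trifluoromethanesulfonate (syn diol)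
Conditions: LiBH4, MeOH, THF, 0 °C; aq. NH4Cl
Reagents that add atoms: none
Why: Reductive cleavage of an N-acyl oxazolidinone with borohydride: hydride attacks the exocyclic carbonyl, takes C9 to the alcohol level and releases the auxiliary, while triflate, acetal and silyl ether are inert and the descriptor at C3 changes from R to S only through the change in CIP ranking.

Step 11
Reactants: 18 syn diol
Product: 19 2-{(1R,2S)-3-(tert-butyldiphenylsilyloxy)-1-[3,5-dimethoxy-4-(triisopropylsilyloxy)phenyl]-1-hydroxypropan-2-yl}-4-(1,3-dioxolan-2-yl)-6-methoxyphenyl trifluoromethanesulfonate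
Conditions: t-BuPh2SiCl, imidazole, CH2Cl2, 0 °C → rt
Reagents that add atoms: tert-butylchlorodiphenylsilane, CC(C)(C)[Si](Cl)(c1ccccc1)c1ccccc1
Why: Sterically controlled monosilylation of a diol: the bulky chlorosilane reacts with the primary C9 hydroxyl much faster than with the secondary benzylic C2 hydroxyl, which is crowded by both aryl rings.

Step 12
Reactants: 19 silyl ether acetal
Product: 20 2-{(1R,2S)-3-(tert-butyldiphenylsilyloxy)-1-[3,5-dimethoxy-4-(triisopropylsilyloxy)phenyl]-1-hydroxypropan-2-yl}-4-formyl-6-methoxyphenyl trifluoromethanesulfonate (key-step precursor)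
Conditions: 1 M aq. HCl, THF, rt
Reagents that add atoms: water, O
Why: Specific-acid-catalysed acetal hydrolysis: loss of glycol from the protonated dioxolane is expected to be much faster than ionisation of the C2 benzylic alcohol, and both silyl ethers and the triflate tolerate dilute aqueous acid.

Step 13
Reactants: 20 syn hydroxy triflate aldehyde
Product: 21 (2R,3S)-3-[(tert-butyldiphenylsilyloxy)methyl]-2-[3,5-dimethoxy-4-(triisopropylsilyloxy)phenyl]-7-methoxy-2,3-dihydrobenzofuran-5-carbaldehyde (trans)
Conditions: Pd(OAc)2 (5 mol %), 2-(di-tert-butylphosphino)-1,1'-binaphthyl (7 mol %), Cs2CO3, 4 Å MS, toluene, 75 °C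
Reagents that add atoms: none
Why: Zerovalent palladium, generated in situ from Pd(OAc)2 and the phosphine, inserts into the C7a–OTf bond, Cs2CO3 deprotonates the coordinated C2 hydroxyl to give an oxapalladacycle, and C–O reductive elimination releases the ether and the catalyst. The closest known reaction type is the Buchwald–Hartwig-type intramolecular aryl etherification, established for enantioenriched secondary alcohols with aryl halides and sulfonates. The dihydrofuran ring closes by contraction of the six-membered palladacycle (Pd, C7a, C3a, C3, C2, O), formally a 5-exo closure of O1 onto C7a. No stereocentre is created and none is at risk, because every bond at C2 and C3 stays intact, so the (1R,2S) syn diol is carried over into the (2R,3S) trans ring. The step needs selectivity between the two oxygens, secured by the silyl cap on the C9 oxygen, and it needs reductive elimination to beat β-hydride loss from the benzylic alkoxide, which the steric pressure of the di-tert-butyl(binaphthyl)phosphine and the electron-withdrawing C5 formyl group para to C7a should ensure. Dry toluene, sieves and the mild carbonate base keep S–O cleavage of the triflate and silyl migration slow.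

Step 14
Reactants: 21 dihydrobenzofuran aldehyde; 22 triethyl phosphonoacetate
Product: 24 ethyl (E)-3-{(2R,3S)-3-[(tert-butyldiphenylsilyloxy)methyl]-2-[3,5-dimethoxy-4-(triisopropylsilyloxy)phenyl]-7-methoxy-2,3-dihydrobenzofuran-5-yl}acrylate, via sodium phosphonate carbanion 23 (not isolated)
Conditions: 22, NaH, THF, 0 °C; then 21, 0 °C → rt
Reagents that add atoms: none
Why: Horner–Wadsworth–Emmons olefination: the stabilised phosphonate anion adds reversibly to the aromatic aldehyde and collapses along the lower-energy pathway to the E enoate, while no C–H at C2 or C3 is acidic enough to be at risk.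

Step 15
Reactants: 24 E enoate
Product: 25 (E)-3-{(2R,3S)-3-[(tert-butyldiphenylsilyloxy)methyl]-2-[3,5-dimethoxy-4-(triisopropylsilyloxy)phenyl]-7-methoxy-2,3-dihydrobenzofuran-5-yl}prop-2-en-1-ol
Conditions: i-Bu2AlH, CH2Cl2, −78 °C; aq. potassium sodium tartrate
Reagents that add atoms: none
Why: 1,2-Reduction of an α,β-unsaturated ester with a dialkylaluminium hydride: two hydride transfers at low temperature take the ester to the E allylic alcohol without touching the alkene, the aryl ethers or the silyl ethers.

Step 16
Reactants: 25 bis-silyl ether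
Product: 26 (2R,3S)-2-(4-hydroxy-3,5-dimethoxyphenyl)-3-(hydroxymethyl)-5-[(E)-3-hydroxyprop-1-enyl]-7-methoxy-2,3-dihydrobenzofuran (target)
Conditions: Bu4NF, AcOH, THF, 0 °C → rt
Reagents that add atoms: none
Why: Fluoride-induced desilylation: formation of strong Si–F bonds frees the ring A phenol and the C9 hydroxyl in one operation, and the acetic acid buffer keeps the liberated phenol protonated so that the para-hydroxybenzyl aryl ether at C2 does not open towards a quinone methide.

Compound list
1 | vanillin | COc1cc(C=O)ccc1O | starting material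
2 | 4-(allyloxy)-3-methoxybenzaldehyde | C=CCOc1ccc(C=O)cc1OC | intermediate
3 | 3-allyl-5-methoxy-4-oxocyclohexa-1,5-diene-1-carbaldehyde (ortho-allyl cyclohexadienone, formed in situ) | C=CCC1C=C(C=O)C=C(OC)C1=O | intermediate
4 | 3-allyl-4-hydroxy-5-methoxybenzaldehyde | C=CCc1cc(C=O)cc(OC)c1O | intermediate
5 | 2-allyl-4-formyl-6-methoxyphenyl trifluoromethanesulfonate | C=CCc1cc(C=O)cc(OC)c1OS(=O)(=O)C(F)(F)F | intermediate
6 | 2-allyl-4-(1,3-dioxolan-2-yl)-6-methoxyphenyl trifluoromethanesulfonate | C=CCc1cc(C2OCCO2)cc(OC)c1OS(=O)(=O)C(F)(F)F | intermediate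
7 | 2-(2,3-dihydroxypropyl)-4-(1,3-dioxolan-2-yl)-6-methoxyphenyl trifluoromethanesulfonate (racemic diol, formed in situ) | OCC(O)Cc1cc(C2OCCO2)cc(OC)c1OS(=O)(=O)C(F)(F)F | intermediate
8 | 4-(1,3-dioxolan-2-yl)-2-methoxy-6-(2-oxoethyl)phenyl trifluoromethanesulfonate | O=CCc1cc(C2OCCO2)cc(OC)c1OS(=O)(=O)C(F)(F)F | intermediate
9 | 2-[5-(1,3-dioxolan-2-yl)-3-methoxy-2-(trifluoromethylsulfonyloxy)phenyl]acetic acid | OC(=O)Cc1cc(C2OCCO2)cc(OC)c1OS(=O)(=O)C(F)(F)F | intermediate
10 | (R)-4-benzyl-2-oxazolidinone | O=C1N[C@H](Cc2ccccc2)CO1 | starting material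
11 | mixed anhydride of 9 and pivalic acid (formed in situ) | CC(C)(C)C(=O)OC(=O)Cc1cc(C2OCCO2)cc(OC)c1OS(=O)(=O)C(F)(F)F | intermediate
12 | (R)-4-benzyl-3-(arylacetyl)oxazolidin-2-one, aryl = ring B with dioxolane, OMe and OTf | O=C(Cc1cc(C2OCCO2)cc(OC)c1OS(=O)(=O)C(F)(F)F)N1[C@H](Cc2ccccc2)COC1=O | intermediate
13 | syringaldehyde | COc1cc(C=O)cc(OC)c1O | starting material
14 | 3,5-dimethoxy-4-(triisopropylsilyloxy)benzaldehyde | COc1cc(C=O)cc(OC)c1O[Si](C(C)C)(C(C)C)C(C)C | intermediate
15 | Z dibutylboron enolate of 12 (formed in situ) | CCCCB(CCCC)O/C(=C\c1cc(C2OCCO2)cc(OC)c1OS(=O)(=O)C(F)(F)F)N1[C@H](Cc2ccccc2)COC1=O | intermediate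
16 | dibutylboron aldolate of 17 (formed in situ) | COc1cc([C@H](OB(CCCC)CCCC)[C@H](C(=O)N2[C@H](Cc3ccccc3)COC2=O)c2cc(C3OCCO3)cc(OC)c2OS(=O)(=O)C(F)(F)F)cc(OC)c1O[Si](C(C)C)(C(C)C)C(C)C | intermediate
17 | (2R,3R) syn aldol adduct on the (R)-auxiliary | COc1cc([C@H](O)[C@H](C(=O)N2[C@H](Cc3ccccc3)COC2=O)c2cc(C3OCCO3)cc(OC)c2OS(=O)(=O)C(F)(F)F)cc(OC)c1O[Si](C(C)C)(C(C)C)C(C)C | intermediate
18 | (1R,2S) syn 1,2-diarylpropane-1,3-diol, ring B with dioxolane, OMe and OTf | COc1cc([C@H](O)[C@H](CO)c2cc(C3OCCO3)cc(OC)c2OS(=O)(=O)C(F)(F)F)cc(OC)c1O[Si](C(C)C)(C(C)C)C(C)C | intermediate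
19 | primary tert-butyldiphenylsilyl ether of 18 | COc1cc([C@H](O)[C@H](CO[Si](c2ccccc2)(c2ccccc2)C(C)(C)C)c2cc(C3OCCO3)cc(OC)c2OS(=O)(=O)C(F)(F)F)cc(OC)c1O[Si](C(C)C)(C(C)C)C(C)C | intermediate
20 | key-step precursor: (1R,2S) syn hydroxy silyl ether, ring B with CHO, OMe and OTf | COc1cc([C@H](O)[C@H](CO[Si](c2ccccc2)(c2ccccc2)C(C)(C)C)c2cc(C=O)cc(OC)c2OS(=O)(=O)C(F)(F)F)cc(OC)c1O[Si](C(C)C)(C(C)C)C(C)C | intermediate
21 | key-step product: (2R,3S) trans 2-aryl-3-(silyloxymethyl)-7-methoxy-2,3-dihydrobenzofuran-5-carbaldehyde | COc1cc([C@@H]2Oc3c(OC)cc(C=O)cc3[C@H]2CO[Si](c4ccccc4)(c4ccccc4)C(C)(C)C)cc(OC)c1O[Si](C(C)C)(C(C)C)C(C)C | intermediate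
22 | triethyl phosphonoacetate | CCOC(=O)CP(=O)(OCC)OCC | starting material
23 | sodium salt of the triethyl phosphonoacetate carbanion (formed in situ) | [Na+].CCOC(=O)[CH-]P(=O)(OCC)OCC | intermediate
24 | ethyl (E)-acrylate at C5 of the (2R,3S) dihydrobenzofuran | COc1cc([C@@H]2Oc3c(OC)cc(/C=C/C(=O)OCC)cc3[C@H]2CO[Si](c4ccccc4)(c4ccccc4)C(C)(C)C)cc(OC)c1O[Si](C(C)C)(C(C)C)C(C)C | intermediate
25 | (E)-allylic alcohol, both silyl ethers still in place | COc1cc([C@@H]2Oc3c(OC)cc(/C=C/CO)cc3[C@H]2CO[Si](c4ccccc4)(c4ccccc4)C(C)(C)C)cc(OC)c1O[Si](C(C)C)(C(C)C)C(C)C | intermediate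
26 | (2R,3S)-2-(4-hydroxy-3,5-dimethoxyphenyl)-3-(hydroxymethyl)-5-[(E)-3-hydroxyprop-1-enyl]-7-methoxy-2,3-dihydrobenzofuran | COc1cc([C@@H]2Oc3c(OC)cc(/C=C/CO)cc3[C@H]2CO)cc(OC)c1O | target

Total step count: 16. Longest linear sequence: 15 steps (vanillin through steps 1–7 and 9–16). Step 8 is the one-step side branch from syringaldehyde.

Steps most likely to fail

1. **Step 13 (key step).**
   - Risk: β-hydride elimination from the palladium-bound benzylic alkoxide (oxidising the carbinol and reducing C7a).
   - Risk: base-induced S–O cleavage of the triflate.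
   - Risk: migration of the silyl group from the C9 oxygen to the C2 oxygen, followed by closure through the wrong oxygen.
   - Fallback: form the other ring C–O bond, O1–C2, by cationic chemistry that is well known for phenylcoumarans. Setting out from 20, the activated triflate is cleaved at sulfur with aqueous Et4NOH in dioxane at room temperature. This gives 3-{(1R,2S)-3-(tert-butyldiphenylsilyloxy)-1-[3,5-dimethoxy-4-(triisopropylsilyloxy)phenyl]-1-hydroxypropan-2-yl}-4-hydroxy-5-methoxybenzaldehyde F1. Catalytic BF3·OEt2 in CH2Cl2 at −20 °C then ionises the benzylic alcohol, which ring A stabilises as a cation. The neighbouring phenol captures the cation on the face away from the C3 substituent, which should give the trans ring. C3 takes no part, so it keeps the absolute configuration and dictates C2. The sequence comes back to the route at 21.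

2. **Step 9.**
   - Risk: reversible addition of the stabilised arylacetyl enolate to an electron-rich aldehyde, together with crowding by the ortho triflate. This would erode syn selectivity at C2 while the auxiliary still fixes C3.
   - Fallback: set C2 by substrate-controlled ketone reduction instead of by the aldol transition state. The C2-epimeric material is carried through steps 10 and 11. Setting out from 19 (as the epimer mixture), Dess–Martin periodinane in CH2Cl2 with NaHCO3 gives 2-{(S)-3-(tert-butyldiphenylsilyloxy)-1-[3,5-dimethoxy-4-(triisopropylsilyloxy)phenyl]-1-oxopropan-2-yl}-4-(1,3-dioxolan-2-yl)-6-methoxyphenyl trifluoromethanesulfonate F2. Reduction with LiBH(s-Bu)3 in THF at −78 °C should follow the Felkin–Anh model. Ring B acts as the large group perpendicular to the carbonyl and hydride passes the C3 hydrogen, which places hydroxyl and ring B syn. Neutral oxidation and cold, fast reduction protect the enolisable C3 centre. The sequence comes back to the route at stereochemically uniform 19.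

3. **Step 10.**
   - Risk: retro-aldol fragmentation of the metal alkoxide before hydride delivery.
   - Risk: attack at the endocyclic carbonyl of the hindered imide.
   - Fallback: remove the alkoxide from play before reduction. Setting out from 17, Et3SiOTf and 2,6-lutidine in CH2Cl2 at −78 °C give the C2 triethylsilyl ether of the aldol adduct F3. LiBH4/MeOH in THF at 0 °C gives the primary alcohol carrying the C2 triethylsilyl ether F4. t-BuPh2SiCl and imidazole give the fully silylated acetal F5. The dilute HCl/THF treatment of step 12 then removes the labile triethylsilyl group and the dioxolane together. The sequence comes back to the route at 20, at the cost of one extra operation.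

Further compounds
F1 | step 13 | 3-{(1R,2S)-3-(tert-butyldiphenylsilyloxy)-1-[3,5-dimethoxy-4-(triisopropylsilyloxy)phenyl]-1-hydroxypropan-2-yl}-4-hydroxy-5-methoxybenzaldehyde | COc1cc([C@H](O)[C@H](CO[Si](c2ccccc2)(c2ccccc2)C(C)(C)C)c2cc(C=O)cc(OC)c2O)cc(OC)c1O[Si](C(C)C)(C(C)C)C(C)C
F2 | step 9 | 2-{(S)-3-(tert-butyldiphenylsilyloxy)-1-[3,5-dimethoxy-4-(triisopropylsilyloxy)phenyl]-1-oxopropan-2-yl}-4-(1,3-dioxolan-2-yl)-6-methoxyphenyl trifluoromethanesulfonate | COc1cc(C(=O)[C@H](CO[Si](c2ccccc2)(c2ccccc2)C(C)(C)C)c2cc(C3OCCO3)cc(OC)c2OS(=O)(=O)C(F)(F)F)cc(OC)c1O[Si](C(C)C)(C(C)C)C(C)C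
F3 | step 10 | C2 triethylsilyl ether of aldol adduct 17, (2R,3R) on the (R)-auxiliary | COc1cc([C@H](O[Si](CC)(CC)CC)[C@H](C(=O)N2[C@H](Cc3ccccc3)COC2=O)c2cc(C3OCCO3)cc(OC)c2OS(=O)(=O)C(F)(F)F)cc(OC)c1O[Si](C(C)C)(C(C)C)C(C)C
F4 | step 10 | (1R,2S) primary alcohol with C2 triethylsilyl ether | COc1cc([C@H](O[Si](CC)(CC)CC)[C@H](CO)c2cc(C3OCCO3)cc(OC)c2OS(=O)(=O)C(F)(F)F)cc(OC)c1O[Si](C(C)C)(C(C)C)C(C)C
F5 | step 10 | (1R,2S) C2 triethylsilyl, C9 tert-butyldiphenylsilyl bis-ether with dioxolane | COc1cc([C@H](O[Si](CC)(CC)CC)[C@H](CO[Si](c2ccccc2)(c2ccccc2)C(C)(C)C)c2cc(C3OCCO3)cc(OC)c2OS(=O)(=O)C(F)(F)F)cc(OC)c1O[Si](C(C)C)(C(C)C)C(C)C
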